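**Retrosynthetic overview**
1. Gibberellin A(36) ⇐ α-ketol (C19 ketone, C20 carbinol) by periodate cleavage of C19–C20, which unmasks the 19-CO2H and the 20-CHO on C10.
2. α-Ketol ⇐ bridged ketone C4–C19(=O)–C20H2–C10 by enolate hydroxylation; bridged ketone ⇐ cyclopropyl ketone by Li/NH3 cleavage of C20–C1.
3. Cyclopropyl ketone ⇐ C19 diazoketone + Δ1(10) alkene (intramolecular cyclopropanation puts C20 on the α-face of C10).
4. Δ1(10)-19-acid ⇐ gibberellin A(7) by reductive opening of the allylic 19,10-lactone.
5. No ring of the target is built new: rings A–D and seven stereocentres come from gibberellin A(7); a cyclopropane (C1–C10–C20) and a cyclopentanone (C4–C19–C20–C10–C5) are made on ring A and cut again.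

Assumption: gibberellin A(7) (a fermentation product sold as the pure compound) counts as a commercial starting material, so this is a relay synthesis. α/β are the usual gibberellin descriptors (C19, C20 and the lactone bridge α; 3-OH β).

**Step 1**
Reactants: 1 gibberellin A(7)
Product: 3 silyl-protected gibberellin A(7) benzyl ester (3β-OSiEt3; C7 CO2Bn), via benzyl ester 2 (not isolated)
Conditions: BnBr (1.05 equiv), KHCO3, DMF, rt; then imidazole, Et3SiCl, DMAP (cat.), rt
Reagents that add atoms: benzyl bromide BrCc1ccccc1; chlorotriethylsilane CC[Si](Cl)(CC)CC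
Why: Chemoselective SN2 O-alkylation of the carboxylate followed by imidazole-mediated silylation of the 3β-alcohol protects both groups without touching a stereocentre; the benzyl ester is later removed by the Li/NH3 of step 5, and the silyl ether blocks retro-aldol and carbenoid O–H insertion.

**Step 2**
Reactants: 3 silyl-protected gibberellin A(7) benzyl ester
Product: 5 Δ1(10)-19-acid (lactone opened; C2 now CH2; C7 CO2Bn; 3β-OSiEt3), via tributylstannyl 19-carboxylate 4 (not isolated)
Conditions: Pd(PPh3)4 (5 mol%), Bu3SnH (1.5 equiv), THF, 0 °C → rt; 0.5 M HCl wash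
Reagents that add atoms: none
Why: Allylic hydrogenolysis (Tsuji–Trost-type ionisation, then hydride transfer): zerovalent palladium opens the strained tertiary allylic lactone anti to the carboxylate to a C10–C1–C2 π-allyl complex, and the Pd–H formed from Bu3SnH reductively eliminates at the less substituted terminus C2, giving the trisubstituted Δ1(10) alkene and the C19 acid with no new stereocentre.

**Step 3**
Reactants: 5 Δ1(10)-19-acid
Product: 7 C19 diazomethyl ketone, via C19 acid chloride 6 (not isolated)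
Conditions: 1-chloro-N,N,2-trimethylprop-1-en-1-amine (1.2 equiv), CH2Cl2, 0 °C → rt; then CH2N2 (excess), Et2O, 0 °C
Reagents that add atoms: diazomethane C=[N+]=[N-]
Why: Neutral acid-chloride formation with the α-chloroenamine and acylation of diazomethane (first stage of an Arndt–Eistert sequence) convert the hindered C19 acid into the diazoketone without acid that would relactonise the Δ1(10) acid or cleave the silyl ether.

**Step 4**
Reactants: 7 C19 diazomethyl ketone
Product: 8 cyclopropyl ketone (C20 bonded to C19, C1 and C10 on the α-face)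
Conditions: Cu(acac)2 (5 mol%), ClCH2CH2Cl, reflux, slow addition
Reagents that add atoms: none
Why: Intramolecular copper-carbenoid cyclopropanation of a γ,δ-unsaturated diazoketone: because C19 is axial on the α-face of C4, the carbene carbon (future C20) can only reach the α-face of C1=C10, which sets the quaternary C10 in the natural configuration together with the transient C1 and C20 centres.

**Step 5**
Reactants: 8 cyclopropyl ketone
Product: 10 bridged keto acid (C4–C19(=O)–C20H2–C10; free C7 CO2H; 3β-OSiEt3), via dilithium enolate carboxylate 9 (not isolated)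
Conditions: Li (5 equiv), NH3(l)/THF, −78 °C, 10 min; then solid NH4Cl; acidify to pH 3
Reagents that add atoms: none
Why: Dissolving-metal reduction of a cyclopropyl ketone: the ketyl opens the α-bond that gives the less substituted carbanion (C20–C1, secondary C1, not quaternary C10), leaving the bicyclo[3.2.1]octanone as its enolate, while the same electrons cleave the benzyl ester to the reduction-proof carboxylate; C10 is retained and C1 and C20 become CH2.

**Step 6**
Reactants: 10 bridged keto acid
Product: 12 C20 hydroxy ketone acid, via dipotassium enolate carboxylate 11 (not isolated)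
Conditions: KN(SiMe3)2 (2.4 equiv), THF, −78 °C; then trans-2-(phenylsulfonyl)-3-phenyloxaziridine (1.3 equiv), −78 °C; AcOH quench
Reagents that add atoms: trans-2-(phenylsulfonyl)-3-phenyloxaziridine O=S(=O)(c1ccccc1)N1OC1c1ccccc1
Why: Davis enolate oxidation: the first equivalent of base makes the carboxylate (which keeps the C6 hydrogen from epimerising), the second the only possible ketone enolate (C4 is quaternary), and the oxaziridine transfers oxygen to C20 from the face away from C6 without touching the alkene; this C20 centre is erased in step 7, so its configuration does not matter.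

**Step 7**
Reactants: 12 C20 hydroxy ketone acid
Product: 14 gibberellin A(36), via silyl-protected aldehyde diacid 13 (not isolated)
Conditions: H5IO6 (2.5 equiv), THF/H2O 3:1, 0 °C → rt; then 1 M HCl (cat.), rt
Reagents that add atoms: orthoperiodic acid OI(=O)(O)(O)(O)O (new C19 carboxyl oxygen); water O (the same oxygen by exchange)
Why: Periodate (Malaprade-type) cleavage of the α-hydroxy ketone cuts C19–C20 into the C19 acid and the C20 aldehyde on the intact quaternary C10, and the acidic aqueous medium then hydrolyses the triethylsilyl ether, giving the target (in equilibrium with its 19,20-lactol) with all eight stereocentres in place.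

**Compound list**
1 | Gibberellin A(7): 3β-hydroxy-1,16-diene, 19→10 γ-lactone on the α-face, C7 acid | C=C1C[C@]23C[C@H]1CC[C@H]2[C@]1(O4)C=C[C@H](O)[C@@](C)(C4=O)[C@H]1[C@@H]3C(=O)O | starting material
2 | Benzyl ester of 1 (C7 CO2Bn) | C=C1C[C@]23C[C@H]1CC[C@H]2[C@]1(O4)C=C[C@H](O)[C@@](C)(C4=O)[C@H]1[C@@H]3C(=O)OCc1ccccc1 | intermediate
3 | 3-O-Triethylsilyl gibberellin A(7) benzyl ester | C=C1C[C@]23C[C@H]1CC[C@H]2[C@]1(O4)C=C[C@H](O[Si](CC)(CC)CC)[C@@](C)(C4=O)[C@H]1[C@@H]3C(=O)OCc1ccccc1 | intermediate
4 | Tributylstannyl ester of acid 5 (C19 CO2SnBu3) | C=C1C[C@]23C[C@H]1CC[C@H]2C1=CC[C@H](O[Si](CC)(CC)CC)[C@@](C)(C(=O)O[Sn](CCCC)(CCCC)CCCC)[C@H]1[C@@H]3C(=O)OCc1ccccc1 | intermediate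
5 | Δ1(10)-19-acid: C1=C10 double bond, C2 CH2, free 4α-CO2H, 3β-OSiEt3, C7 CO2Bn, 16-ene | C=C1C[C@]23C[C@H]1CC[C@H]2C1=CC[C@H](O[Si](CC)(CC)CC)[C@@](C)(C(=O)O)[C@H]1[C@@H]3C(=O)OCc1ccccc1 | intermediate
6 | C19 acid chloride of 5 | C=C1C[C@]23C[C@H]1CC[C@H]2C1=CC[C@H](O[Si](CC)(CC)CC)[C@@](C)(C(=O)Cl)[C@H]1[C@@H]3C(=O)OCc1ccccc1 | intermediate
7 | C19 diazomethyl ketone (4α-C(=O)CH=N2), otherwise as 5 | C=C1C[C@]23C[C@H]1CC[C@H]2C1=CC[C@H](O[Si](CC)(CC)CC)[C@@](C)(C(=O)C=[N+]=[N-])[C@H]1[C@@H]3C(=O)OCc1ccccc1 | intermediate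
8 | Cyclopropyl ketone: C20 (CH) bonded to C19(=O), C1 and C10 on the α-face (tricyclo[3.2.1.0(2,7)]octan-6-one on ring A); 3β-OSiEt3; C7 CO2Bn | C=C1C[C@]23C[C@H]1CC[C@H]2[C@]14[C@@H]5C[C@H](O[Si](CC)(CC)CC)[C@@](C)(C(=O)[C@H]45)[C@H]1[C@@H]3C(=O)OCc1ccccc1 | intermediate
9 | Dilithium salt of 10 (C19=C20 enolate, C7 carboxylate) | C=C1C[C@]23C[C@H]1CC[C@H]2[C@]14CC[C@H](O[Si](CC)(CC)CC)[C@@](C)(C([O-])=C4)[C@H]1[C@@H]3C(=O)[O-].[Li+].[Li+] | intermediate
10 | Bridged keto acid: C4–C19(=O)–C20H2–C10 α-bridge, C1 and C2 CH2, 3β-OSiEt3, free C7 CO2H, 16-ene | C=C1C[C@]23C[C@H]1CC[C@H]2[C@]14CC[C@H](O[Si](CC)(CC)CC)[C@@](C)(C(=O)C4)[C@H]1[C@@H]3C(=O)O | intermediate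
11 | Dipotassium salt of 10 (C19=C20 enolate, C7 carboxylate) | C=C1C[C@]23C[C@H]1CC[C@H]2[C@]14CC[C@H](O[Si](CC)(CC)CC)[C@@](C)(C([O-])=C4)[C@H]1[C@@H]3C(=O)[O-].[K+].[K+] | intermediate
12 | α-Ketol acid: as 10 with C20 = CH(OH), OH on the face toward C1–C3 (the C20 epimer serves equally) | C=C1C[C@]23C[C@H]1CC[C@H]2[C@]14CC[C@H](O[Si](CC)(CC)CC)[C@@](C)(C(=O)[C@H]4O)[C@H]1[C@@H]3C(=O)O | intermediate
13 | 3-O-Triethylsilyl gibberellin A(36) (4α-CO2H, 10α-CHO, C7 CO2H) | C=C1C[C@]23C[C@H]1CC[C@H]2[C@]1(C=O)CC[C@H](O[Si](CC)(CC)CC)[C@@](C)(C(=O)O)[C@H]1[C@@H]3C(=O)O | intermediate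
14 | Gibberellin A(36): 3β-hydroxy, 4α-CO2H (C19), 10α-CHO (C20), C7 CO2H, 16-ene | C=C1C[C@]23C[C@H]1CC[C@H]2[C@]1(C=O)CC[C@H](O)[C@@](C)(C(=O)O)[C@H]1[C@@H]3C(=O)O | target

**Totals**
Total step count: 7. Longest linear sequence: 7 steps (fully linear from 1).

**Steps most likely to fail**

Step 2 (the hydride may go to C10, or the π-allyl complex may lose a β-hydrogen to give a diene). The fallback sets out from compound 1 and comes back at compound 5. Gibberellin A(7) itself, with no ester present, is reduced with Li in NH3/THF at −78 °C; the 3-alkoxide is too poor a leaving group for β-elimination and the allyl anion is protonated at C2, giving the Δ1(10) diacid F1. Iodolactonisation (I2, NaHCO3, aqueous THF) closes only the α-face C19 acid back onto C10, because the C7 acid could only form a bridged lactone, and gives the 1β-iodo 19,10-lactone 7-acid F2, which tells the two carboxyls apart. Benzylation and silylation as in step 1 give the protected iodolactone F3. Zn dust in THF/aqueous NH4Cl then eliminates the trans-diaxial iodide and carboxylate and returns acid 5.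

Step 5 (both cyclopropane bonds next to the ketyl overlap, so some cleavage toward C10 or over-reduction is possible). The fallback sets out from compound 8 and comes back at compound 10, and it controls regiochemistry by sterics instead of electron transfer. NaSePh (from PhSeSePh and NaBH4, DMF, 90 °C) attacks the secondary cyclopropane carbon C1 in an SN2-type homoconjugate opening, which the quaternary C10 cannot undergo, and at the same time dealkylates the benzyl ester, giving the 1β-phenylselanyl keto acid F4. Bu3SnH with AIBN in toluene at 80 °C removes the selenium and gives keto acid 10.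

Step 6 (the dianion may be poorly soluble or enolise incompletely). The fallback sets out from compound 10 and comes back at compound 13. Me3SiOTf and Et3N in CH2Cl2 at 0 °C give the bis-silyl enol ether ester F5 (C19=C20 trimethylsilyl enol ether, C7 trimethylsilyl ester). One equivalent of ozone in CH2Cl2/pyridine at −78 °C, then Me2S and aqueous work-up, cleaves the electron-rich enol ether in preference to the 16-ene and gives the silyl-protected aldehyde diacid 13, which the acid stage of step 7 converts into 14.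

**Further compounds**
F1 | step 2 | Δ1(10) diacid: 3β-hydroxy-1(10),16-diene-7,19-dioic acid | C=C1C[C@]23C[C@H]1CC[C@H]2C1=CC[C@H](O)[C@@](C)(C(=O)O)[C@H]1[C@@H]3C(=O)O
F2 | step 2 | 1β-iodo 19,10-lactone 7-acid (3β-OH, 16-ene) | C=C1C[C@]23C[C@H]1CC[C@H]2[C@]1(O4)[C@H](I)C[C@H](O)[C@@](C)(C4=O)[C@H]1[C@@H]3C(=O)O
F3 | step 2 | protected iodolactone (1β-iodo, 3β-OSiEt3, C7 CO2Bn) | C=C1C[C@]23C[C@H]1CC[C@H]2[C@]1(O4)[C@H](I)C[C@H](O[Si](CC)(CC)CC)[C@@](C)(C4=O)[C@H]1[C@@H]3C(=O)OCc1ccccc1
F4 | step 5 | 1β-phenylselanyl keto acid (as 10 with SePh on C1) | C=C1C[C@]23C[C@H]1CC[C@H]2[C@]14[C@H]([Se]c5ccccc5)C[C@H](O[Si](CC)(CC)CC)[C@@](C)(C(=O)C4)[C@H]1[C@@H]3C(=O)O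
F5 | step 6 | bis-silyl enol ether ester (C19=C20 OSiMe3, C7 CO2SiMe3) | C=C1C[C@]23C[C@H]1CC[C@H]2[C@]14CC[C@H](O[Si](CC)(CC)CC)[C@@](C)(C(O[Si](C)(C)C)=C4)[C@H]1[C@@H]3C(=O)O[Si](C)(C)C
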